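**Retrosynthetic overview**

- The strategy rests on C4, an aroyl carbon on C4a of ring A, ortho to the carbon C8a that carries O1. C3–C4 and O1–C2 of the pyranone (ring C) are therefore cut together, and C2 and C3 come from an alkyne placed between the formyl C–H and the ortho O–H of a 4-O-protected salicylaldehyde.
- The alkyne carries the complete 8-methoxy-2,2-dimethyl-2H-chromen-6-yl unit on the carbon that becomes C3 and SiMe3 on the carbon that becomes C2. Silicon steers the insertion and is afterwards replaced by hydrogen.
- The aryl(silyl)alkyne is cut at the C(sp)–C6 bond (Sonogashira) to the 6-bromochromene. Its pyran ring is cut back to the 1,1-dimethylpropargyl ether of 4-bromo-2-methoxyphenol (Claisen rearrangement and electrocyclization).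
- Ring order: the dimethylpyran ring of the chromene first (thermal), then the pyranone ring C (oxidative annulation under trivalent rhodium catalysis). C2 protodesilylation and removal of the methoxymethyl (MOM) group finish the route.

Key step: step 5

Remark: the target has no stereocentre, so no stereocontrol is needed; any 12 formed by loss of the C2 silyl group already during step 5 would pass through step 6 unchanged.

**Route**

Step 1
Reactants: 1 4-bromo-2-methoxyphenol; 2 3-chloro-3-methylbut-1-yne
Product: 3 4-bromo-2-methoxy-1-[(2-methylbut-3-yn-2-yl)oxy]benzene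
Conditions: 2 (1.5 equiv), DBU, CuCl2·2H2O (1 mol%), MeCN, 0 °C to rt
Reagents that add atoms: none
Why: Copper-catalysed propargylic etherification of the phenoxide with the tertiary propargylic chloride is the standard entry to aryl 1,1-dimethylpropargyl ethers and should tolerate the aryl bromide and the ortho methoxy group.

Step 2
Reactants: 3 4-bromo-2-methoxy-1-[(2-methylbut-3-yn-2-yl)oxy]benzene
Product: 6 6-bromo-8-methoxy-2,2-dimethyl-2H-chromene, via allenylphenol 4 (not isolated), via quinone methide 5 (not isolated)
Conditions: PhNEt2, 190 °C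
Reagents that add atoms: none
Why: An aromatic propargyl Claisen rearrangement to the only free ortho carbon gives allenylphenol 4, a 1,5-hydrogen shift gives the Z-configured ortho-quinone methide 5, and oxa-6π electrocyclization closes the 2,2-dimethylpyran ring, which leaves bromine para to the ring oxygen (C6) and the methoxy group at C8.

Step 3
Reactants: 6 6-bromo-8-methoxy-2,2-dimethyl-2H-chromene; 7 ethynyltrimethylsilane
Product: 8 [(8-methoxy-2,2-dimethyl-2H-chromen-6-yl)ethynyl]trimethylsilane
Conditions: 7 (1.5 equiv), PdCl2(PPh3)2 (3 mol%), CuI (5 mol%), Et3N/THF, 70 °C, sealed tube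
Reagents that add atoms: none
Why: Sonogashira coupling of the aryl bromide with the terminal alkyne should proceed with the cis-disubstituted chromene alkene and the aryl ethers as spectators, and the C–Si bond is kept because no fluoride or hydroxide is present.

Step 4
Reactants: 9 2,4-dihydroxybenzaldehyde
Product: 10 2-hydroxy-4-(methoxymethoxy)benzaldehyde
Conditions: MOMCl (1.1 equiv), K2CO3, acetone, 0 °C to rt
Reagents that add atoms: chloromethyl methyl ether (MOMCl), COCCl
Why: Regioselective O-alkylation (MOM protection) should occur at the 4-hydroxyl, which is the more acidic one (para to the formyl group), while the 2-hydroxyl is held in a hydrogen bond to the formyl oxygen.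

Step 5
Reactants: 10 2-hydroxy-4-(methoxymethoxy)benzaldehyde; 8 [(8-methoxy-2,2-dimethyl-2H-chromen-6-yl)ethynyl]trimethylsilane
Product: 11 7-(methoxymethoxy)-3-(8-methoxy-2,2-dimethyl-2H-chromen-6-yl)-2-(trimethylsilyl)-4H-chromen-4-one
Conditions: 10 (1.3 equiv), [Cp*RhCl2]2 (2.5 mol%), anhydrous Cu(OAc)2 (2.1 equiv), o-xylene, 120 °C, N2
Reagents that add atoms: none
Why: Proposed new method: deprotonated 10 binds Cp*Rh (trivalent rhodium) through the phenoxide, acetate-assisted cleavage of the formyl C–H bond gives a five-membered acyl rhodacycle, alkyne 8 inserts into the Rh–acyl bond, and C–O reductive elimination from the seven-membered oxarhodacycle releases 11 and monovalent rhodium, which Cu(OAc)2 reoxidizes. The closest known reaction type is the rhodium-catalysed oxidative C–H/O–H annulation of salicylaldehydes with diaryl- and dialkylalkynes to 2,3-disubstituted chromones; an aryl(silyl)alkyne has not been established as partner in this aldehyde annulation, hence the label. The pyranone (ring C) closes as a six-membered ring in a formal [4+2] mode, C3–C4 by migratory insertion and then O1–C2 by reductive elimination, the phenol oxygen ending on the silyl-bearing carbon. No stereocentre is created. The step needs regioselectivity in the insertion (aryl to C3, silicon to C2), and this is secured by the SiMe3 group, whose bulk is kept away from the short forming acyl–carbon bond and which stabilizes the adjacent Rh–C bond, the bias that places silicon next to the heteroatom in Larock-type and related rhodium annulations of silylalkynes. Chemoselectivity rests on the alkyne out-competing the hindered chromene alkene for insertion and on the absence of silver, fluoride and water, so that the C(sp)–Si bond, the MOM acetal and the aryl ethers stay intact.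

Step 6
Reactants: 11 7-(methoxymethoxy)-3-(8-methoxy-2,2-dimethyl-2H-chromen-6-yl)-2-(trimethylsilyl)-4H-chromen-4-one
Product: 12 7-(methoxymethoxy)-3-(8-methoxy-2,2-dimethyl-2H-chromen-6-yl)-4H-chromen-4-one
Conditions: TBAF (1.2 equiv), AcOH (1.2 equiv), THF, 0 °C to rt
Reagents that add atoms: none
Why: Fluoride-mediated protodesilylation should be easy because the C2–Si bond belongs to a β-silyl enone next to the ring oxygen, so attack of fluoride on silicon releases a stabilized C2 carbanion equivalent that AcOH protonates, while the buffer guards the pyranone against ring opening and the MOM acetal and chromene are untouched.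

Step 7
Reactants: 12 7-(methoxymethoxy)-3-(8-methoxy-2,2-dimethyl-2H-chromen-6-yl)-4H-chromen-4-one
Product: 13 7-hydroxy-3-(8-methoxy-2,2-dimethyl-2H-chromen-6-yl)-4H-chromen-4-one
Conditions: conc. HCl (cat.), MeOH, 50 °C
Reagents that add atoms: none
Why: Acid-catalysed acetal cleavage (MOM deprotection by transacetalization with methanol) should free the 7-hydroxyl, while the aryl methyl ether, the pyranone and the 2,2-dimethylchromene are stable to dilute methanolic acid at this temperature.

**Compound list**

1 | 4-bromo-2-methoxyphenol | COc1cc(Br)ccc1O | starting material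
2 | 3-chloro-3-methylbut-1-yne | CC(C)(Cl)C#C | starting material
3 | 4-bromo-2-methoxy-1-[(2-methylbut-3-yn-2-yl)oxy]benzene | COc1cc(Br)ccc1OC(C)(C)C#C | intermediate
4 | 4-bromo-2-methoxy-6-(3-methylbuta-1,2-dien-1-yl)phenol | COc1cc(Br)cc(C=C=C(C)C)c1O | intermediate
5 | (6Z)-4-bromo-2-methoxy-6-(3-methylbut-2-en-1-ylidene)cyclohexa-2,4-dien-1-one | COC1=CC(Br)=C/C(=C/C=C(C)C)C1=O | intermediate
6 | 6-bromo-8-methoxy-2,2-dimethyl-2H-chromene | COc1cc(Br)cc2c1OC(C)(C)C=C2 | intermediate
7 | ethynyltrimethylsilane | C#C[Si](C)(C)C | starting material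
8 | [(8-methoxy-2,2-dimethyl-2H-chromen-6-yl)ethynyl]trimethylsilane | COc1cc(C#C[Si](C)(C)C)cc2c1OC(C)(C)C=C2 | intermediate
9 | 2,4-dihydroxybenzaldehyde | O=Cc1ccc(O)cc1O | starting material
10 | 2-hydroxy-4-(methoxymethoxy)benzaldehyde | COCOc1ccc(C=O)c(O)c1 | intermediate
11 | 7-(methoxymethoxy)-3-(8-methoxy-2,2-dimethyl-2H-chromen-6-yl)-2-(trimethylsilyl)-4H-chromen-4-one | COCOc1ccc2c(c1)oc([Si](C)(C)C)c(-c1cc(OC)c3OC(C)(C)C=Cc3c1)c2=O | intermediate
12 | 7-(methoxymethoxy)-3-(8-methoxy-2,2-dimethyl-2H-chromen-6-yl)-4H-chromen-4-one | COCOc1ccc2c(c1)occ(-c1cc(OC)c3OC(C)(C)C=Cc3c1)c2=O | intermediate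
13 | 7-hydroxy-3-(8-methoxy-2,2-dimethyl-2H-chromen-6-yl)-4H-chromen-4-one | COc1cc(-c2coc3cc(O)ccc3c2=O)cc2c1OC(C)(C)C=C2 | target

**Step count**

Total steps: 7. Longest linear sequence: 6 steps (1 → 3 → 6 → 8 → 11 → 12 → 13).

**Steps most likely to fail**

Step 5 (proposed new method). The insertion may take the opposite orientation and place the aryl group on C2. The alkyne may also lose silicon before insertion and then homocouple oxidatively, or the acyl rhodium may decarbonylate. The fallback is the known Suzuki route to isoflavones. It sets out from bromochromene 6 and returns to the route at 12.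
- Miyaura borylation of 6 (B2pin2, PdCl2(dppf), KOAc, dioxane, 90 °C) should give 2-(8-methoxy-2,2-dimethyl-2H-chromen-6-yl)-4,4,5,5-tetramethyl-1,3,2-dioxaborolane F1.
- In parallel, commercial 2,4-dihydroxyacetophenone is protected at the 4-hydroxyl (MOMCl, K2CO3, acetone) to 1-[2-hydroxy-4-(methoxymethoxy)phenyl]ethan-1-one F2.
- Condensation with N,N-dimethylformamide dimethyl acetal (toluene, 90 °C) should give (2E)-3-(dimethylamino)-1-[2-hydroxy-4-(methoxymethoxy)phenyl]prop-2-en-1-one F3.
- Iodine-induced cyclization (I2, pyridine, CHCl3, rt) should give 3-iodo-7-(methoxymethoxy)-4H-chromen-4-one F4.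
- Suzuki–Miyaura coupling of F4 with F1 (Pd(PPh3)4, K2CO3, DME/H2O, 80 °C) should give 12, which continues with step 7.

Step 7. During the acetal cleavage, acid may add methanol across the electron-rich C3=C4 bond of the chromene or degrade the pyran ring. The fallback avoids acid by using a fluoride-labile phenol protecting group. It sets out from 9 and returns at 13.
- Selective silylation of the 4-hydroxyl of 9 (i-Pr3SiCl, imidazole, CH2Cl2, 0 °C) should give 2-hydroxy-4-{[tri(propan-2-yl)silyl]oxy}benzaldehyde F5.
- Annulation of F5 with 8 under the conditions of step 5 should give 3-(8-methoxy-2,2-dimethyl-2H-chromen-6-yl)-7-{[tri(propan-2-yl)silyl]oxy}-2-(trimethylsilyl)-4H-chromen-4-one F6.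
- One treatment with TBAF/AcOH (2.5 equiv, THF, rt) should cleave both the O–Si and the C2–Si bond and give 13 directly.

Step 3. Oxidative addition of zerovalent palladium into the electron-rich C–Br bond may be slow, so that oxidative homocoupling of the silylacetylene takes over. The fallback builds the alkyne by carbonyl homologation instead of cross-coupling. It sets out from 6 and returns at 8.
- Bromine–lithium exchange (n-BuLi, THF, −78 °C) and quenching with DMF should give 8-methoxy-2,2-dimethyl-2H-chromene-6-carbaldehyde F7.
- Corey–Fuchs olefination (CBr4, PPh3, CH2Cl2, 0 °C) should give 6-(2,2-dibromoethenyl)-8-methoxy-2,2-dimethyl-2H-chromene F8.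
- n-BuLi (2.2 equiv, THF, −78 °C) followed by Me3SiCl should give the lithium acetylide and then 8, which continues with step 5.

**Further compounds**

F1 | step 5 | 2-(8-methoxy-2,2-dimethyl-2H-chromen-6-yl)-4,4,5,5-tetramethyl-1,3,2-dioxaborolane | COc1cc(B2OC(C)(C)C(C)(C)O2)cc2c1OC(C)(C)C=C2
F2 | step 5 | 1-[2-hydroxy-4-(methoxymethoxy)phenyl]ethan-1-one | CC(=O)c1ccc(OCOC)cc1O
F3 | step 5 | (2E)-3-(dimethylamino)-1-[2-hydroxy-4-(methoxymethoxy)phenyl]prop-2-en-1-one | CN(C)/C=C/C(=O)c1ccc(OCOC)cc1O
F4 | step 5 | 3-iodo-7-(methoxymethoxy)-4H-chromen-4-one | COCOc1ccc2c(c1)occ(I)c2=O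
F5 | step 7 | 2-hydroxy-4-{[tri(propan-2-yl)silyl]oxy}benzaldehyde | CC(C)[Si](Oc1ccc(C=O)c(O)c1)(C(C)C)C(C)C
F6 | step 7 | 3-(8-methoxy-2,2-dimethyl-2H-chromen-6-yl)-7-{[tri(propan-2-yl)silyl]oxy}-2-(trimethylsilyl)-4H-chromen-4-one | CC(C)[Si](Oc1ccc2c(c1)oc([Si](C)(C)C)c(-c1cc(OC)c3OC(C)(C)C=Cc3c1)c2=O)(C(C)C)C(C)C
F7 | step 3 | 8-methoxy-2,2-dimethyl-2H-chromene-6-carbaldehyde | COc1cc(C=O)cc2c1OC(C)(C)C=C2
F8 | step 3 | 6-(2,2-dibromoethenyl)-8-methoxy-2,2-dimethyl-2H-chromene | COc1cc(C=C(Br)Br)cc2c1OC(C)(C)C=C2
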